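The readings come from a simulation with made-up constants, noise included.

Amounts first. In both earlier runs substrate and product add up to the charge at the last reading, 100.3% in dawn and 100.7% in summer, with a scatter of 0.5 percentage points on each reading. So I count nothing as lost, and because one product holds two substrate, [product] is the substrate gone divided by two.

To whoever takes the bench: Sunday's, Tuesday's, Friday's and Monday's stand closed and stirred, and you read them at 20 h.

| flask | substrate | remark | time |
|---|---|---|---|
| dawn | 0.14 M | run made earlier |  |
| summer | 0.60 M | run made earlier |  |
| Sunday's | 0.20 M |  | 20 h |
| Tuesday's | 0.30 M |  | 20 h |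
| Friday's | 0.50 M |  | 20 h |
| Monday's | 0.80 M |  | 20 h |

- dawn (time / h: product / %, substrate / %): 0.667: 3.9, 96.6; 2.00: 9.0, 90.2; 4.00: 16.9, 82.9; 5.00: 20.8, 79.4; 8.00: 29.4, 71.4; 10.0: 33.6, 66.7
- summer (time / h: product / %, substrate / %): 0.667: 12.0, 86.7; 2.00: 31.0, 69.5; 4.00: 46.8, 53.8; 5.00: 52.1, 47.3; 8.00: 62.4, 36.7; 10.0: 67.7, 33.0

(scatter of a reading: 0.5 percentage points)

- a species is counted by the substrate in it: one product counts as two
- steps thought possible: 2 substrate <-> product
- "hardly changes" means that all values lie within two and a half points (for a concentration: within two and a half percent of the largest)

* [product] at the end for Sunday's, Tuesday's, Friday's, Monday's, in this order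
* how the row runs (hardly changes / falls, then rises / falls all the way / rises, then falls / rises all the way)

Dawn's last reading gives 0.357 /M/h for the rise of 1/[substrate] per hour, which I call the pairing pace. Summer gives 0.338 /M/h. With a pace this close at these two charges, I read the step as second order. Summer's is the lower, and summer holds 67.7% product against dawn's 33.6%, so some product may be going back.

My rule, for a second-order step with nothing going back and the pace held fixed: the share of substrate left is one over (one plus pace times charge times time). With dawn's pace, the rule gives Sunday's 41.2% substrate left, which reckons to 0.0588 M product. For Monday's it gives 14.9%, which reckons to 0.340 M, though that charge lies above summer's. These figures let nothing go back, so expect less.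

Don't dilute or top up: at 10.0 h summer, charged at 0.60 M, has 33.0% substrate left against 66.7% in dawn, charged at 0.14 M.

The forecast reads 0.057 M, 0.097 M, 0.186 M and 0.32 M, rises all the way, since “product rises steadily with charge”. On Monday's it lies below my 0.340 M.

The flasks give 0.0561 M, 0.0974 M, 0.186 M and 0.324 M: rises all the way.

    2 substrate ⇌ product (K = 21.7 /M, k = 5.21 × 10⁻⁵ /M/s)

At 20.0 h, Sunday's has a relaxation half-life, both ways together, of 9.30 h, about half of the 20 h it has run, and it holds 43.9% substrate where the pairing pace gives 41.2%, with 28.7% standing at 200 h. On Monday's the pace gives 14.9%, less than the 15.6% still standing at 200 h, and that flask holds 19.1% at 20.0 h.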